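The partner turns the precatalyst into catalyst and, with that catalyst, turns each substrate into its product, while the protic impurity consumes partner as well.

left-handed substrate 0.20 M; partner 0.200 M; protic impurity 0.0400 M; precatalyst 30 mM; right-handed substrate 0.20 M

    partner + catalyst + left-handed substrate → catalyst + left-handed product (k1 = 0.129 L² mol⁻² s⁻¹)
    partner + catalyst + right-handed substrate → catalyst + right-handed product (k2 = 0.00653 L² mol⁻² s⁻¹)
    partner + precatalyst → catalyst + spent reagent (k3 = 0.00269 L mol⁻¹ s⁻¹)
    partner + protic impurity → quenched reagent (k4 = 0.0138 L mol⁻¹ s⁻¹)

1. the form that holds most of the catalyst when 10 % of the left-handed substrate and right-handed substrate together are converted (precatalyst / catalyst)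
2. its share of the catalyst then

I replaced time with partner exposure. I defined x as the activation constant times the time integral of partner, which leaves a fraction e to the minus x of the precatalyst in this flask. Partner cancels when the left-handed rate is divided by this clock, leaving one number: the activation gain, the left-handed step's constant times the precatalyst charge over the activation constant, 1.44. The logarithmic fall of the left-handed substrate equals this gain times the excess of x over the fraction activated.

I gave the left-handed substrate 95.2 % of the conversion at 10 % overall, so it lost 19.0 % of its own charge, a logarithmic fall of 0.211. The required excess was therefore 0.147. Expanding the exponential for small x, I found a first value of x of 0.542, and with the next term of the expansion I got 55.4 % of the precatalyst unactivated, more than the catalyst formed.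

The forecast gave precatalyst at 55 %, holding that “the result depends only on the partner exposure needed, not on the time taken”. The simulation gave precatalyst at 55.2 % after 25.1 min, with catalyst at 44.8 %.

With partner and left-handed substrate as charged, the left-handed step's rate was 0.31 min⁻¹ per catalyst, 9.59 times faster than activation at 0.032 min⁻¹ per precatalyst, and multiplying that ratio by the charge ratio of precatalyst to left-handed substrate, 0.150, returns the gain of 1.44. In the flask with twice the precatalyst the gain doubles, and to leading order the exposure needed changes by a factor of 0.707, while the time to that conversion there changed by a factor of 0.685.

The numbers of this flask stand for no real mixture; the result is computed.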